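## Retrosynthetic overview

1. Target ⇒ methyl ester 33 (esterase hydrolysis last) ⇒ C–N disconnection of the enamide into 2-iodo epoxy enone 31 and primary dienamide 14 (Cu-catalysed amidation).
2. 31 ⇒ epoxy quinol 29: oxirane from a cis-diol with net retention, ketone from the secondary allylic alcohol; both carbinols from a singlet-oxygen [4+2] on diene 20, anti to the acetonide.
3. 20 ⇒ B-alkyl Suzuki coupling of bromodiene acetonide 17 with methyl pent-4-enoate 18; 17 ⇒ bromobenzene by toluene-dioxygenase cis-dihydroxylation (fixes the absolute configuration of the core).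
4. 14 ⇒ two Wittig olefinations on the differentiated syn-2,4-dimethylpentane-1,5-diol 9 ⇒ Zr-catalysed carboalumination of alkene 7 ⇒ Negishi vinylation of iodide 5 ⇒ Rh-catalysed asymmetric hydrogenation of acrylate 1.
5. Ring order: the carbocycle is taken intact from the arene (dearomatised, not built); temporary dioxolane; temporary 2,3-dioxabicyclo[2.2.2]octene; oxirane last.

Assumption: the recombinant toluene dioxygenase strain E. coli JM109(pDTG601), pig liver esterase and both antipodes of the chiral catalysts are taken as purchasable; in step 1 the ligand antipode is the one that gives the R ester.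

## Route

### Fragment 1: side-chain amide 14

Step 1
Reactants: 1 methyl 2-(hydroxymethyl)acrylate
Product: 2 methyl (2R)-3-hydroxy-2-methylpropanoate
Conditions: H2 (10 bar), [Rh(cod)2]BF4 (0.5 mol%), chiral bisphospholane ligand of the Me-DuPhos class (0.55 mol%), CH2Cl2, 25 °C
Reagents that add atoms: none
Why: Rh-catalysed asymmetric hydrogenation of a hydroxyl-chelating 1,1-disubstituted acrylate, in which the chiral diphosphine selects one alkene face and sets C2 as R (about 98% ee), the first stereocentre.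

Step 2
Reactants: 2 methyl (2R)-3-hydroxy-2-methylpropanoate
Product: 3 methyl (2R)-3-[(tert-butyldimethylsilyl)oxy]-2-methylpropanoate
Conditions: TBSCl, imidazole, DMF, 0 °C to rt
Reagents that add atoms: tert-butyldimethylsilyl chloride CC(C)(C)[Si](C)(C)Cl
Why: Standard silylation of the primary alcohol, which leaves the stereocentre untouched.

Step 3
Reactants: 3 methyl (2R)-3-[(tert-butyldimethylsilyl)oxy]-2-methylpropanoate
Product: 4 (2S)-3-[(tert-butyldimethylsilyl)oxy]-2-methylpropan-1-ol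
Conditions: i-Bu2AlH (2.5 equiv), CH2Cl2, −78 to 0 °C; aq. KNaC4H4O6 work-up
Reagents that add atoms: none
Why: Aluminium hydride reduction of the ester to the primary alcohol under non-basic work-up, so no silyl migration (which would racemise) occurs.

Step 4
Reactants: 4 (2S)-3-[(tert-butyldimethylsilyl)oxy]-2-methylpropan-1-ol
Product: 5 tert-butyl{[(2R)-3-iodo-2-methylpropyl]oxy}dimethylsilane
Conditions: I2, PPh3, imidazole, CH2Cl2, 0 °C to rt
Reagents that add atoms: iodine II
Why: Appel-type (Garegg–Samuelsson) iodination at the primary carbon; the stereocentre is not involved.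

Step 5
Reactants: 5 tert-butyl{[(2R)-3-iodo-2-methylpropyl]oxy}dimethylsilane
Product: 7 tert-butyldimethyl{[(2S)-2-methylpent-4-en-1-yl]oxy}silane, via alkylzinc iodide 6 (not isolated)
Conditions: Zn dust (activated), LiCl, THF, 40 °C; then vinyl bromide, Pd(dppf)Cl2 (3 mol%), THF, rt
Reagents that add atoms: vinyl bromide C=CBr
Why: Zinc insertion followed by Negishi sp3–sp2 cross-coupling; the metallated carbon is not stereogenic, so the β-stereocentre is carried through unchanged.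

Step 6
Reactants: 7 tert-butyldimethyl{[(2S)-2-methylpent-4-en-1-yl]oxy}silane
Product: 9 (2R,4S)-5-[(tert-butyldimethylsilyl)oxy]-2,4-dimethylpentan-1-ol, via alkyldimethylalane 8 (not isolated)
Conditions: Me3Al (2.5 equiv), (−)-bis(1-neomenthylindenyl)zirconium dichloride, (−)-(NMI)2ZrCl2 (5 mol%), methylaluminoxane (MeAlO)n (1 equiv), CH2Cl2, 0 °C to rt; then dry O2, 0 °C to rt; aq. NaOH work-up
Reagents that add atoms: trimethylaluminium C[Al](C)C; dioxygen O=O
Why: Zr-catalysed asymmetric carboalumination (Negishi ZACA) adds Me–Al across the terminal alkene under catalyst control (new centre R, syn to the existing one, about 8:1, minor anti isomer removed by chromatography), and O2 oxidises the C–Al bond with retention.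

Step 7
Reactants: 9 (2R,4S)-5-[(tert-butyldimethylsilyl)oxy]-2,4-dimethylpentan-1-ol
Product: 10 (2R,4S)-5-[(tert-butyldimethylsilyl)oxy]-2,4-dimethylpentanal
Conditions: TEMPO (10 mol%), PhI(OAc)2 (1.1 equiv), CH2Cl2, rt
Reagents that add atoms: none
Why: Nitroxyl-catalysed alcohol oxidation under base-free conditions, which stops at the aldehyde and avoids α-epimerisation.

Step 8
Reactants: 10 (2R,4S)-5-[(tert-butyldimethylsilyl)oxy]-2,4-dimethylpentanal
Product: 11 tert-butyldimethyl{[(2S,4R)-2,4,6-trimethylhept-5-en-1-yl]oxy}silane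
Conditions: i-PrPPh3I (1.5 equiv), n-BuLi (1.4 equiv), THF, 0 °C; then 10, −78 °C to rt
Reagents that add atoms: isopropyltriphenylphosphonium iodide CC(C)[P+](c1ccccc1)(c1ccccc1)c1ccccc1.[I-]
Why: Wittig olefination with a non-stabilised ylide gives the isopropylidene alkene (no geometry issue), and addition at low temperature keeps the α-stereocentre.

Step 9
Reactants: 11 tert-butyldimethyl{[(2S,4R)-2,4,6-trimethylhept-5-en-1-yl]oxy}silane
Product: 12 (2S,4R)-2,4,6-trimethylhept-5-en-1-ol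
Conditions: Bu4NF (1.2 equiv), THF, 0 °C to rt
Reagents that add atoms: none
Why: Fluoride-mediated desilylation of the primary silyl ether.

Step 10
Reactants: 12 (2S,4R)-2,4,6-trimethylhept-5-en-1-ol
Product: 13 (2S,4R)-2,4,6-trimethylhept-5-enal
Conditions: TEMPO (10 mol%), PhI(OAc)2 (1.1 equiv), CH2Cl2, rt; used crude
Reagents that add atoms: none
Why: Base-free nitroxyl-catalysed oxidation that tolerates the trisubstituted alkene and does not epimerise the α-methyl aldehyde.

Step 11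
Reactants: 13 (2S,4R)-2,4,6-trimethylhept-5-enal
Product: 14 (2E,4S,6R)-4,6,8-trimethylnona-2,7-dienamide
Conditions: Ph3P=CHCONH2 (1.3 equiv), CH2Cl2, rt to 40 °C
Reagents that add atoms: (carbamoylmethylene)triphenylphosphorane NC(=O)C=P(c1ccccc1)(c1ccccc1)c1ccccc1
Why: Wittig reaction with an amide-stabilised ylide gives the E-enamide selectively under neutral conditions, which keep the adjacent stereocentre.

### Fragment 2: epoxy quinol core, coupling and end game

Step 12
Reactants: 15 bromobenzene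
Product: 16 (1S,2S)-3-bromocyclohexa-3,5-diene-1,2-diol
Conditions: E. coli JM109(pDTG601) whole cells expressing toluene dioxygenase, air, glucose feed, phosphate buffer pH 7.2, 30 °C, fed-batch; EtOAc extraction
Reagents that add atoms: dioxygen O=O
Why: Enzymatic arene cis-dihydroxylation by a Rieske non-heme iron dioxygenase (toluene dioxygenase), whose active site delivers both oxygen atoms to one face at C2–C3 of the achiral arene and gives a single enantiomer (>99% ee).

Step 13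
Reactants: 16 (1S,2S)-3-bromocyclohexa-3,5-diene-1,2-diol
Product: 17 (3aS,7aS)-4-bromo-2,2-dimethyl-3a,7a-dihydro-1,3-benzodioxole
Conditions: 2,2-dimethoxypropane, p-TsOH (cat.), acetone, 0 °C; used at once
Reagents that add atoms: 2,2-dimethoxypropane COC(C)(C)OC
Why: Acetonide formation (ketalisation) protects the cis-diol and shields one face of the diene for the later cycloaddition.

Step 14
Reactants: 17 (3aS,7aS)-4-bromo-2,2-dimethyl-3a,7a-dihydro-1,3-benzodioxole; 18 methyl pent-4-enoate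
Product: 20 methyl 5-[(3aR,7aS)-2,2-dimethyl-3a,7a-dihydro-1,3-benzodioxol-4-yl]pentanoate, via B-alkyl-9-BBN 19 (not isolated)
Conditions: 18, 9-BBN-H (0.5 M in THF), 0 °C to rt; then 17, Pd(dppf)Cl2 (5 mol%), AsPh3 (5 mol%), Cs2CO3 (2 equiv), DMF/THF/H2O, rt
Reagents that add atoms: none
Why: Anti-Markovnikov hydroboration followed by B-alkyl Suzuki–Miyaura coupling at the vinyl bromide installs the ester chain at room temperature without touching the stereocentres.

Step 15
Reactants: 20 methyl 5-[(3aR,7aS)-2,2-dimethyl-3a,7a-dihydro-1,3-benzodioxol-4-yl]pentanoate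
Product: 22 methyl 5-[(3aS,4S,7R,7aS)-4,7-dihydroxy-2,2-dimethyl-3a,4,7,7a-tetrahydro-1,3-benzodioxol-4-yl]pentanoate, via endoperoxide 21 (not isolated)
Conditions: O2, tetraphenylporphyrin (1 mol%), visible light, CH2Cl2, −78 °C; then thiourea (1.5 equiv), MeOH, −78 °C to rt
Reagents that add atoms: dioxygen O=O
Why: Singlet-oxygen [4+2] cycloaddition to the cyclic diene occurs on the face anti to the acetonide and thiourea reduces the O–O bond, so the tertiary C4 and secondary C7 carbinols are both set trans to the dioxolane oxygens.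

Step 16
Reactants: 22 methyl 5-[(3aS,4S,7R,7aS)-4,7-dihydroxy-2,2-dimethyl-3a,4,7,7a-tetrahydro-1,3-benzodioxol-4-yl]pentanoate
Product: 23 methyl 5-[(3aS,4S,7R,7aR)-7-[(tert-butyldiphenylsilyl)oxy]-4-hydroxy-2,2-dimethyl-3a,4,7,7a-tetrahydro-1,3-benzodioxol-4-yl]pentanoate
Conditions: TBDPSCl (1.2 equiv), imidazole, DMF, rt
Reagents that add atoms: tert-butyldiphenylsilyl chloride CC(C)(C)[Si](Cl)(c1ccccc1)c1ccccc1
Why: Selective silylation of the secondary allylic alcohol, since the tertiary alcohol does not react with the bulky chlorosilane.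

Step 17
Reactants: 23 methyl 5-[(3aS,4S,7R,7aR)-7-[(tert-butyldiphenylsilyl)oxy]-4-hydroxy-2,2-dimethyl-3a,4,7,7a-tetrahydro-1,3-benzodioxol-4-yl]pentanoate
Product: 24 methyl 5-[(1S,4R,5R,6S)-4-[(tert-butyldiphenylsilyl)oxy]-1,5,6-trihydroxycyclohex-2-en-1-yl]pentanoate
Conditions: camphorsulfonic acid (10 mol%), MeOH, rt; Et3N quench
Reagents that add atoms: none
Why: Acid-catalysed transketalisation removes the acetonide while the TBDPS ether and the methyl ester survive.

Step 18
Reactants: 24 methyl 5-[(1S,4R,5R,6S)-4-[(tert-butyldiphenylsilyl)oxy]-1,5,6-trihydroxycyclohex-2-en-1-yl]pentanoate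
Product: 27 methyl 5-[(1S,2S,5R,6R)-5-[(tert-butyldiphenylsilyl)oxy]-2-hydroxy-7-oxabicyclo[4.1.0]hept-3-en-2-yl]pentanoate, via cyclic orthoacetate 25 (not isolated), via trans bromo acetate 26 (not isolated)
Conditions: MeC(OMe)3 (1.5 equiv), PPTS (5 mol%), CH2Cl2, rt, evaporate; AcBr (1.2 equiv), CH2Cl2, 0 °C, evaporate; K2CO3 (2 equiv), MeOH, 0 °C
Reagents that add atoms: none
Why: Kolb–Sharpless one-pot conversion of a cis-diol into an epoxide, in which bromide opens the acetoxonium ion with inversion and the freed alkoxide closes by SN2 with a second inversion, so the oxirane sits on the original diol face and therefore anti to the tertiary OH.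

Step 19
Reactants: 27 methyl 5-[(1S,2S,5R,6R)-5-[(tert-butyldiphenylsilyl)oxy]-2-hydroxy-7-oxabicyclo[4.1.0]hept-3-en-2-yl]pentanoate
Product: 28 methyl 5-[(1S,2S,5R,6S)-2,5-dihydroxy-7-oxabicyclo[4.1.0]hept-3-en-2-yl]pentanoate
Conditions: HF·pyridine, pyridine, THF, 0 °C to rt
Reagents that add atoms: none
Why: Fluoride desilylation under slightly acidic conditions forms no free alkoxide, so the trans epoxy alcohol cannot undergo Payne rearrangement.

Step 20
Reactants: 28 methyl 5-[(1S,2S,5R,6S)-2,5-dihydroxy-7-oxabicyclo[4.1.0]hept-3-en-2-yl]pentanoate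
Product: 29 methyl 5-[(1S,2S,6R)-2-hydroxy-5-oxo-7-oxabicyclo[4.1.0]hept-3-en-2-yl]pentanoate
Conditions: Dess–Martin periodinane (1.3 equiv), CH2Cl2, 0 °C to rt
Reagents that add atoms: none
Why: Dess–Martin oxidation converts the secondary allylic alcohol into the enone, while the tertiary alcohol cannot be oxidised.

Step 21
Reactants: 29 methyl 5-[(1S,2S,6R)-2-hydroxy-5-oxo-7-oxabicyclo[4.1.0]hept-3-en-2-yl]pentanoate
Product: 30 methyl 5-[(1S,2S,6R)-2-hydroxy-4-iodo-5-oxo-7-oxabicyclo[4.1.0]hept-3-en-2-yl]pentanoate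
Conditions: I2 (2 equiv), pyridine/CH2Cl2 1:1, 0 °C to rt
Reagents that add atoms: iodine II
Why: Johnson α-iodination of the enone (pyridine conjugate addition, iodination of the enolate, elimination) places iodine only at the α-carbon.

Step 22
Reactants: 30 methyl 5-[(1S,2S,6R)-2-hydroxy-4-iodo-5-oxo-7-oxabicyclo[4.1.0]hept-3-en-2-yl]pentanoate
Product: 31 methyl 5-[(1S,2S,6R)-4-iodo-5-oxo-2-[(triethylsilyl)oxy]-7-oxabicyclo[4.1.0]hept-3-en-2-yl]pentanoate
Conditions: Et3SiOTf (1.5 equiv), 2,6-lutidine (3 equiv), CH2Cl2, −78 to −20 °C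
Reagents that add atoms: triethylsilyl trifluoromethanesulfonate CC[Si](CC)(CC)OS(=O)(=O)C(F)(F)F
Why: Silylation of the tertiary alcohol with a silyl triflate blocks alkoxide formation, and with it Payne rearrangement, in the basic coupling that follows.

Step 23
Reactants: 31 methyl 5-[(1S,2S,6R)-4-iodo-5-oxo-2-[(triethylsilyl)oxy]-7-oxabicyclo[4.1.0]hept-3-en-2-yl]pentanoate; 14 (2E,4S,6R)-4,6,8-trimethylnona-2,7-dienamide
Product: 32 methyl 5-[(1S,2S,6R)-5-oxo-2-[(triethylsilyl)oxy]-4-{[(2E,4S,6R)-4,6,8-trimethylnona-2,7-dienoyl]amino}-7-oxabicyclo[4.1.0]hept-3-en-2-yl]pentanoate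
Conditions: CuI (20 mol%), N,N'-dimethylethylenediamine (40 mol%), Cs2CO3 (1.5 equiv), THF, 60 °C
Reagents that add atoms: none
Why: Copper-catalysed Goldberg–Buchwald amidation of the vinyl iodide with the primary amide forms the 2-amido enone with the double bond kept in place and joins the two fragments.

Step 24
Reactants: 32 methyl 5-[(1S,2S,6R)-5-oxo-2-[(triethylsilyl)oxy]-4-{[(2E,4S,6R)-4,6,8-trimethylnona-2,7-dienoyl]amino}-7-oxabicyclo[4.1.0]hept-3-en-2-yl]pentanoate
Product: 33 methyl 5-[(1S,2S,6R)-2-hydroxy-5-oxo-4-{[(2E,4S,6R)-4,6,8-trimethylnona-2,7-dienoyl]amino}-7-oxabicyclo[4.1.0]hept-3-en-2-yl]pentanoate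
Conditions: HF·pyridine, pyridine, THF, 0 °C to rt
Reagents that add atoms: none
Why: Buffered fluoride desilylation frees the tertiary alcohol without base, leaving epoxide, enamide and ester intact.

Step 25
Reactants: 33 methyl 5-[(1S,2S,6R)-2-hydroxy-5-oxo-4-{[(2E,4S,6R)-4,6,8-trimethylnona-2,7-dienoyl]amino}-7-oxabicyclo[4.1.0]hept-3-en-2-yl]pentanoate
Product: 34 5-[(1S,2S,6R)-2-hydroxy-5-oxo-4-{[(2E,4S,6R)-4,6,8-trimethylnona-2,7-dienoyl]amino}-7-oxabicyclo[4.1.0]hept-3-en-2-yl]pentanoic acid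
Conditions: pig liver esterase, 0.1 M phosphate buffer pH 7.5/acetone 9:1, 30 °C; then NaH2PO4 to pH 4, EtOAc extraction
Reagents that add atoms: water O
Why: Enzymatic ester hydrolysis by a carboxylesterase (serine hydrolase) at neutral pH cleaves only the unhindered methyl ester and avoids the hydroxide that would open or migrate the epoxide.

## Compound list

1 | methyl 2-(hydroxymethyl)acrylate | C=C(CO)C(=O)OC | starting material
2 | methyl (2R)-3-hydroxy-2-methylpropanoate | COC(=O)[C@H](C)CO | intermediate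
3 | methyl (2R)-3-[(tert-butyldimethylsilyl)oxy]-2-methylpropanoate | COC(=O)[C@H](C)CO[Si](C)(C)C(C)(C)C | intermediate
4 | (2S)-3-[(tert-butyldimethylsilyl)oxy]-2-methylpropan-1-ol | OC[C@H](C)CO[Si](C)(C)C(C)(C)C | intermediate
5 | tert-butyl{[(2R)-3-iodo-2-methylpropyl]oxy}dimethylsilane | IC[C@H](C)CO[Si](C)(C)C(C)(C)C | intermediate
6 | [(2R)-3-[(tert-butyldimethylsilyl)oxy]-2-methylpropyl]zinc iodide (alkylzinc iodide, not isolated) | I[Zn]C[C@H](C)CO[Si](C)(C)C(C)(C)C | intermediate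
7 | tert-butyldimethyl{[(2S)-2-methylpent-4-en-1-yl]oxy}silane | C=CC[C@H](C)CO[Si](C)(C)C(C)(C)C | intermediate
8 | [(2R,4S)-5-[(tert-butyldimethylsilyl)oxy]-2,4-dimethylpentyl]dimethylalane (alkyldimethylalane, not isolated) | C[Al](C)C[C@H](C)C[C@H](C)CO[Si](C)(C)C(C)(C)C | intermediate
9 | (2R,4S)-5-[(tert-butyldimethylsilyl)oxy]-2,4-dimethylpentan-1-ol | OC[C@H](C)C[C@H](C)CO[Si](C)(C)C(C)(C)C | intermediate
10 | (2R,4S)-5-[(tert-butyldimethylsilyl)oxy]-2,4-dimethylpentanal | O=C[C@H](C)C[C@H](C)CO[Si](C)(C)C(C)(C)C | intermediate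
11 | tert-butyldimethyl{[(2S,4R)-2,4,6-trimethylhept-5-en-1-yl]oxy}silane | CC(C)=C[C@H](C)C[C@H](C)CO[Si](C)(C)C(C)(C)C | intermediate
12 | (2S,4R)-2,4,6-trimethylhept-5-en-1-ol | CC(C)=C[C@H](C)C[C@H](C)CO | intermediate
13 | (2S,4R)-2,4,6-trimethylhept-5-enal | CC(C)=C[C@H](C)C[C@H](C)C=O | intermediate
14 | (2E,4S,6R)-4,6,8-trimethylnona-2,7-dienamide | CC(C)=C[C@H](C)C[C@H](C)/C=C/C(N)=O | intermediate
15 | bromobenzene | Brc1ccccc1 | starting material
16 | (1S,2S)-3-bromocyclohexa-3,5-diene-1,2-diol | O[C@H]1C=CC=C(Br)[C@H]1O | intermediate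
17 | (3aS,7aS)-4-bromo-2,2-dimethyl-3a,7a-dihydro-1,3-benzodioxole | CC1(C)O[C@H]2C=CC=C(Br)[C@H]2O1 | intermediate
18 | methyl pent-4-enoate | C=CCCC(=O)OC | starting material
19 | methyl 5-(9-borabicyclo[3.3.1]nonan-9-yl)pentanoate (B-alkyl-9-BBN, not isolated) | COC(=O)CCCCB1C2CCCC1CCC2 | intermediate
20 | methyl 5-[(3aR,7aS)-2,2-dimethyl-3a,7a-dihydro-1,3-benzodioxol-4-yl]pentanoate | CC1(C)O[C@H]2C=CC=C(CCCCC(=O)OC)[C@H]2O1 | intermediate
21 | endoperoxide (not isolated): 4,7-epidioxide of 20, O–O bridge across C4 and C7 on the face opposite the dioxolane, C5=C6 alkene, (3aS,4S,7R,7aR) | CC1(C)O[C@H]2[C@H]3C=C[C@](CCCCC(=O)OC)(OO3)[C@H]2O1 | intermediate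
22 | methyl 5-[(3aS,4S,7R,7aS)-4,7-dihydroxy-2,2-dimethyl-3a,4,7,7a-tetrahydro-1,3-benzodioxol-4-yl]pentanoate | CC1(C)O[C@H]2[C@H](O)C=C[C@@](O)(CCCCC(=O)OC)[C@H]2O1 | intermediate
23 | methyl 5-[(3aS,4S,7R,7aR)-7-[(tert-butyldiphenylsilyl)oxy]-4-hydroxy-2,2-dimethyl-3a,4,7,7a-tetrahydro-1,3-benzodioxol-4-yl]pentanoate | CC1(C)O[C@H]2[C@H](O[Si](c3ccccc3)(c3ccccc3)C(C)(C)C)C=C[C@@](O)(CCCCC(=O)OC)[C@H]2O1 | intermediate
24 | methyl 5-[(1S,4R,5R,6S)-4-[(tert-butyldiphenylsilyl)oxy]-1,5,6-trihydroxycyclohex-2-en-1-yl]pentanoate | O[C@H]1[C@H](O[Si](c2ccccc2)(c2ccccc2)C(C)(C)C)C=C[C@@](O)(CCCCC(=O)OC)[C@H]1O | intermediate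
25 | cyclic orthoacetate (not isolated): 2-methoxy-2-methyl-1,3-dioxolane across the cis-diol of 24, mixture at the orthoester carbon | COC1(C)O[C@H]2[C@H](O[Si](c3ccccc3)(c3ccccc3)C(C)(C)C)C=C[C@@](O)(CCCCC(=O)OC)[C@H]2O1 | intermediate
26 | trans bromo acetate (not isolated): bromine on the carbon next to the silyloxy carbon and cis to the silyloxy group, acetate on the carbon next to the carbinol and trans to the bromine | Br[C@@H]1[C@H](O[Si](c2ccccc2)(c2ccccc2)C(C)(C)C)C=C[C@@](O)(CCCCC(=O)OC)[C@H]1OC(C)=O | intermediate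
27 | methyl 5-[(1S,2S,5R,6R)-5-[(tert-butyldiphenylsilyl)oxy]-2-hydroxy-7-oxabicyclo[4.1.0]hept-3-en-2-yl]pentanoate | O1[C@H]2[C@H](O[Si](c3ccccc3)(c3ccccc3)C(C)(C)C)C=C[C@@](O)(CCCCC(=O)OC)[C@@H]12 | intermediate
28 | methyl 5-[(1S,2S,5R,6S)-2,5-dihydroxy-7-oxabicyclo[4.1.0]hept-3-en-2-yl]pentanoate | O1[C@H]2[C@H](O)C=C[C@@](O)(CCCCC(=O)OC)[C@@H]12 | intermediate
29 | methyl 5-[(1S,2S,6R)-2-hydroxy-5-oxo-7-oxabicyclo[4.1.0]hept-3-en-2-yl]pentanoate | C1=C[C@@](O)(CCCCC(=O)OC)[C@H]2O[C@H]2C1=O | intermediate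
30 | methyl 5-[(1S,2S,6R)-2-hydroxy-4-iodo-5-oxo-7-oxabicyclo[4.1.0]hept-3-en-2-yl]pentanoate | IC1=C[C@@](O)(CCCCC(=O)OC)[C@H]2O[C@H]2C1=O | intermediate
31 | methyl 5-[(1S,2S,6R)-4-iodo-5-oxo-2-[(triethylsilyl)oxy]-7-oxabicyclo[4.1.0]hept-3-en-2-yl]pentanoate | IC1=C[C@@](O[Si](CC)(CC)CC)(CCCCC(=O)OC)[C@H]2O[C@H]2C1=O | intermediate
32 | methyl 5-[(1S,2S,6R)-5-oxo-2-[(triethylsilyl)oxy]-4-{[(2E,4S,6R)-4,6,8-trimethylnona-2,7-dienoyl]amino}-7-oxabicyclo[4.1.0]hept-3-en-2-yl]pentanoate | CC(C)=C[C@H](C)C[C@H](C)/C=C/C(=O)NC1=C[C@@](O[Si](CC)(CC)CC)(CCCCC(=O)OC)[C@H]2O[C@H]2C1=O | intermediate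
33 | methyl 5-[(1S,2S,6R)-2-hydroxy-5-oxo-4-{[(2E,4S,6R)-4,6,8-trimethylnona-2,7-dienoyl]amino}-7-oxabicyclo[4.1.0]hept-3-en-2-yl]pentanoate | CC(C)=C[C@H](C)C[C@H](C)/C=C/C(=O)NC1=C[C@@](O)(CCCCC(=O)OC)[C@H]2O[C@H]2C1=O | intermediate
34 | 5-[(1S,2S,6R)-2-hydroxy-5-oxo-4-{[(2E,4S,6R)-4,6,8-trimethylnona-2,7-dienoyl]amino}-7-oxabicyclo[4.1.0]hept-3-en-2-yl]pentanoic acid | CC(C)=C[C@H](C)C[C@H](C)/C=C/C(=O)NC1=C[C@@](O)(CCCCC(=O)O)[C@H]2O[C@H]2C1=O | target

## Step count and risks

Total step count: 25.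
Longest linear sequence: 14 steps (15 to 34, steps 12–25; the branch 1 to 14 to 34, steps 1–11 and 23–25, is equally 14).

The three steps most likely to fail:

Step 23 (copper-catalysed amidation of the base-sensitive iodo enone). The fallback sets out from 31 and comes back at 32. Palladium-catalysed coupling of 31 with tert-butyl carbamate (Pd2(dba)3, Xantphos, Cs2CO3, dioxane, 60 °C) gives the Boc enecarbamate F1. In parallel, aldehyde 13 is taken by Wittig reaction with Ph3P=CHCO2Me to methyl (2E,4S,6R)-4,6,8-trimethylnona-2,7-dienoate F2, saponified (LiOH, THF/H2O) to (2E,4S,6R)-4,6,8-trimethylnona-2,7-dienoic acid F3 and converted with oxalyl chloride and catalytic DMF into the acid chloride F4. Deprotonation of F1 with LiN(SiMe3)2 at −78 °C and acylation with F4 gives the N-Boc imide F5, and selective Boc cleavage with Mg(ClO4)2 (cat.) in MeCN at 50 °C returns 32. The C–N bond to the ring is thus made with a small, well-behaved carbamate and the side chain is attached by N-acylation instead.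

Step 18 (one-pot diol to epoxide with a free tertiary alcohol nearby). The fallback sets out from 24 and comes back at 27. 1,1'-Thiocarbonyldiimidazole (toluene, 60 °C) converts the cis-diol into the cyclic thionocarbonate F6. Methyl iodide (neat, 50 °C) S-methylates it and iodide opens the ring with inversion to the trans iodo S-methyl thiocarbonate F7. K2CO3 in MeOH at 0 °C then removes the thiocarbonate and closes the oxirane with a second inversion to give 27. This avoids acetyl bromide and any acylation of the tertiary alcohol.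

Step 6 (moderate diastereoselectivity of the second carboalumination). The fallback sets out from 4 and comes back at 9. Oxidation of 4 (TEMPO, PhI(OAc)2) gives (2R)-3-[(tert-butyldimethylsilyl)oxy]-2-methylpropanal F8, used at once. Wittig reaction with Ph3P=C(CH3)CO2Et gives ethyl (2E,4S)-5-[(tert-butyldimethylsilyl)oxy]-2,4-dimethylpent-2-enoate F9, and i-Bu2AlH reduction gives (2E,4S)-5-[(tert-butyldimethylsilyl)oxy]-2,4-dimethylpent-2-en-1-ol F10. Catalyst-controlled asymmetric hydrogenation of the trisubstituted allylic alcohol with a chiral iridium phosphinooxazoline complex, [Ir(cod)(L)][B(C6H3(CF3)2)4], under H2 (50 bar) then sets the second methyl stereocentre syn and returns 9.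

## Further compounds

F1 | step 23 | Boc enecarbamate: methyl 5-[(1S,2S,6R)-4-[(tert-butoxycarbonyl)amino]-5-oxo-2-[(triethylsilyl)oxy]-7-oxabicyclo[4.1.0]hept-3-en-2-yl]pentanoate | CC(C)(C)OC(=O)NC1=C[C@@](O[Si](CC)(CC)CC)(CCCCC(=O)OC)[C@H]2O[C@H]2C1=O
F2 | step 23 | methyl (2E,4S,6R)-4,6,8-trimethylnona-2,7-dienoate | CC(C)=C[C@H](C)C[C@H](C)/C=C/C(=O)OC
F3 | step 23 | (2E,4S,6R)-4,6,8-trimethylnona-2,7-dienoic acid | CC(C)=C[C@H](C)C[C@H](C)/C=C/C(=O)O
F4 | step 23 | acid chloride: (2E,4S,6R)-4,6,8-trimethylnona-2,7-dienoyl chloride | CC(C)=C[C@H](C)C[C@H](C)/C=C/C(=O)Cl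
F5 | step 23 | N-Boc imide: methyl 5-[(1S,2S,6R)-4-{(tert-butoxycarbonyl)[(2E,4S,6R)-4,6,8-trimethylnona-2,7-dienoyl]amino}-5-oxo-2-[(triethylsilyl)oxy]-7-oxabicyclo[4.1.0]hept-3-en-2-yl]pentanoate | CC(C)=C[C@H](C)C[C@H](C)/C=C/C(=O)N(C(=O)OC(C)(C)C)C1=C[C@@](O[Si](CC)(CC)CC)(CCCCC(=O)OC)[C@H]2O[C@H]2C1=O
F6 | step 18 | cyclic thionocarbonate of the cis-diol of 24 | S=C1O[C@H]2[C@H](O[Si](c3ccccc3)(c3ccccc3)C(C)(C)C)C=C[C@@](O)(CCCCC(=O)OC)[C@H]2O1
F7 | step 18 | trans iodo S-methyl thiocarbonate (iodine next to the silyloxy carbon, thiocarbonate next to the carbinol) | I[C@@H]1[C@H](O[Si](c2ccccc2)(c2ccccc2)C(C)(C)C)C=C[C@@](O)(CCCCC(=O)OC)[C@H]1OC(=O)SC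
F8 | step 6 | (2R)-3-[(tert-butyldimethylsilyl)oxy]-2-methylpropanal | O=C[C@H](C)CO[Si](C)(C)C(C)(C)C
F9 | step 6 | ethyl (2E,4S)-5-[(tert-butyldimethylsilyl)oxy]-2,4-dimethylpent-2-enoate | CCOC(=O)/C(C)=C/[C@H](C)CO[Si](C)(C)C(C)(C)C
F10 | step 6 | (2E,4S)-5-[(tert-butyldimethylsilyl)oxy]-2,4-dimethylpent-2-en-1-ol | OC/C(C)=C/[C@H](C)CO[Si](C)(C)C(C)(C)C
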